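## Retrosynthetic overview

1. Eriolangin 25 ← bis-TBS ether 24 (final desilylation only).
2. 24 ← acyclic allenyl aldehyde 23 by one allenic hetero-Pauson–Khand reaction (aldehyde C=O + internal allene C=C + CO). The cyclohexene C–C bond forms first in the metallacycle and the α-methylene-γ-butyrolactone closes in the same operation; no ring exists before this step.
3. 23 ← tetrasubstituted (E)-enal 15 by reagent-controlled propargylboration (α-allenol, sets the ester-bearing carbon), angeloylation and acetal unmasking.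
4. 15 ← (Z)-enol tosylate 11 by stereoretentive Negishi coupling with a dioxolanylmethylzinc; the alkene geometry comes from chelation-controlled O-tosylation of a β-keto Weinreb amide.
5. β-Keto amide ← (S)-citronellic acid 1 (side-chain stereocentre and two ring carbons) + (TBS-oxy)acetaldehyde 7 by aldol addition and oxidation.

Abbreviations: TBS = tert-butyldimethylsilyl, TES = triethylsilyl, Ts = p-toluenesulfonyl, CDI = 1,1′-carbonyldiimidazole.

Assumption: the (S,S)-bis-sulfonamide boron controller of step 9 is taken as the antipode that delivers the propadienyl group to the si face of aldehyde 15; if the first run shows the opposite sense, the (R,R)-controller is used and nothing else changes.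

## Route

Step 1
Reactants: 1 (S)-citronellic acid [(3S)-3,7-dimethyloct-6-enoic acid]
Product: 3 (3S)-N-methoxy-N,3,7-trimethyloct-6-enamide, via acyl imidazolide 2 (not isolated)
Conditions: CDI, CH2Cl2, rt; then MeNH(OMe)·HCl, rt
Reagents that add atoms: N,O-dimethylhydroxylamine hydrochloride CNOC.Cl; 1,1′-carbonyldiimidazole O=C(n1ccnc1)n1ccnc1 (imidazole unit, in 2 only)
Why: Weinreb amide formation through the acyl imidazolide is mild and leaves the trisubstituted alkene and the β-stereocentre untouched.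

Step 2
Reactants: 3 (3S)-N-methoxy-N,3,7-trimethyloct-6-enamide
Product: 5 (3S)-6-hydroxy-N-methoxy-N,3-dimethylhexanamide, via aldehyde 4 (not isolated)
Conditions: O3, CH2Cl2/MeOH, −78 °C; then NaBH4, −78 to 0 °C
Reagents that add atoms: ozone [O-][O+]=O
Why: Ozonolysis cleaves the only alkene and in situ NaBH4 reduction gives the primary alcohol, the Weinreb amide being inert to NaBH4 at this temperature.

Step 3
Reactants: 5 (3S)-6-hydroxy-N-methoxy-N,3-dimethylhexanamide
Product: 6 (3S)-6-(TBS-oxy)-N-methoxy-N,3-dimethylhexanamide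
Conditions: TBSCl, imidazole, DMF, rt
Reagents that add atoms: tert-butyldimethylsilyl chloride CC(C)(C)[Si](C)(C)Cl
Why: Standard silylation of a primary alcohol gives an ether that survives every later step until the final fluoride treatment.

Step 4
Reactants: 6 (3S)-6-(TBS-oxy)-N-methoxy-N,3-dimethylhexanamide; 7 (TBS-oxy)acetaldehyde
Product: 9 aldol adduct (β-hydroxy Weinreb amide; C-2/C-3 diastereomer mixture), via lithium enolate 8 (not isolated)
Conditions: LiN(i-Pr)2, THF, −78 °C; then 7, −78 °C; AcOH quench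
Reagents that add atoms: lithium diisopropylamide [Li]N(C(C)C)C(C)C (Li, in 8 only)
Why: Aldol addition of the Weinreb amide lithium enolate to the aldehyde builds the C–C bond of the future ring alkene; the two new stereocentres form unselectively and are erased in steps 5 and 6.

Step 5
Reactants: 9 aldol adduct
Product: 10 β-keto Weinreb amide (C-2 epimers)
Conditions: Dess–Martin periodinane, CH2Cl2, rt
Reagents that add atoms: none
Why: Dess–Martin oxidation converts the secondary alcohol into the ketone without touching the silyl ethers or the side-chain stereocentre.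

Step 6
Reactants: 10 β-keto Weinreb amide
Product: 11 (2Z)-enol tosylate (tosyloxy cis to the amide; CH2OTBS cis to the sec-alkyl group)
Conditions: TsCl, TMEDA, LiCl, MeCN, 0 °C to rt
Reagents that add atoms: p-toluenesulfonyl chloride Cc1ccc(cc1)S(=O)(=O)Cl
Why: Enol tosylate formation by O-sulfonylation of the lithium-chelated 1,3-dicarbonyl enolate; chelation between the two carbonyl oxygens holds the tosyloxy group cis to the amide and so fixes the tetrasubstituted alkene geometry.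

Step 7
Reactants: 11 (2Z)-enol tosylate; 12 (1,3-dioxolan-2-ylmethyl)zinc bromide
Product: 13 (2E)-4-(TBS-oxy)-3-(1,3-dioxolan-2-ylmethyl)-N-methoxy-N-methyl-2-[(2S)-5-(TBS-oxy)pentan-2-yl]but-2-enamide
Conditions: Pd(OAc)2 (3 mol %), SPhos (6 mol %), THF, 60 °C
Reagents that add atoms: none
Why: Negishi cross-coupling proceeds with retention at the alkenyl carbon, so the masked acetaldehyde arm ends up cis to the amide, and the organozinc does not attack the Weinreb amide.

Step 8
Reactants: 13 (2E)-dioxolanylmethyl enamide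
Product: 15 (2E)-4-(TBS-oxy)-3-(1,3-dioxolan-2-ylmethyl)-2-[(2S)-5-(TBS-oxy)pentan-2-yl]but-2-enal, via aluminium hemiaminal 14 (not isolated)
Conditions: i-Bu2AlH, THF, −78 °C; aq. potassium sodium tartrate
Reagents that add atoms: diisobutylaluminium hydride CC(C)C[AlH]CC(C)C (Al(i-Bu)2 unit, in 14 only)
Why: Weinreb amide reduction stops at the chelated tetrahedral adduct, which releases the enal only on work-up, so there is no over-reduction and no change of alkene geometry.

Step 9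
Reactants: 15 (2E)-enal; 16 allenyltributylstannane
Product: 18 (4S,5E)-6-[(TBS-oxy)methyl]-7-(1,3-dioxolan-2-yl)-5-[(2S)-5-(TBS-oxy)pentan-2-yl]hepta-1,2,5-trien-4-ol, via B-propargyl diazaborolidine 17 (not isolated)
Conditions: (S,S)-TsNHCH(Ph)CH(Ph)NHTs, BBr3, CH2Cl2, 0 °C to rt, evaporate; 16, CH2Cl2, 0 °C to rt; then 15, −78 °C; pH 7 buffer
Reagents that add atoms: boron tribromide BrB(Br)Br; (S,S)-N,N′-ditosyl-1,2-diphenylethane-1,2-diamine Cc1ccc(cc1)S(=O)(=O)N[C@@H](c1ccccc1)[C@@H](NS(=O)(=O)c1ccc(C)cc1)c1ccccc1 (both in 17 only)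
Why: Asymmetric propargylboration: the stannane transfers to boron with allylic transposition, the B-propargyl reagent adds to the aldehyde through a six-membered SE2′ transition state to give the propa-1,2-dienyl carbinol, and the C2-symmetric bis-sulfonamide controller selects the si face and so sets the (S)-carbinol.

Step 10
Reactants: 18 (4S,5E)-allenol; 19 angelic acid [(2Z)-2-methylbut-2-enoic acid]
Product: 21 (4S,5E)-allenyl angelate of 18, via mixed anhydride 20 (not isolated)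
Conditions: 19, 2,4,6-trichlorobenzoyl chloride, Et3N, toluene, rt; then 18, 75 °C
Reagents that add atoms: 2,4,6-trichlorobenzoyl chloride O=C(Cl)c1c(Cl)cc(Cl)cc1Cl (in 20 only)
Why: Yamaguchi-type esterification acylates the hindered alcohol at the angeloyl carbonyl of the mixed anhydride without a nucleophilic catalyst, which avoids Z to E isomerisation of the angelate and retains the carbinol configuration.

Step 11
Reactants: 21 allenyl angelate
Product: 23 (3E,5S)-3-[(TBS-oxy)methyl]-5-[(2Z)-2-methylbut-2-enoyloxy]-4-[(2S)-5-(TBS-oxy)pentan-2-yl]octa-3,6,7-trienal, via collidinium salt 22 (not isolated)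
Conditions: TESOTf, 2,4,6-collidine, CH2Cl2, 0 °C; then H2O
Reagents that add atoms: water O; triethylsilyl triflate CC[Si](CC)(CC)OS(=O)(=O)C(F)(F)F; 2,4,6-collidine Cc1cc(C)nc(C)c1 (the last two in 22 only)
Why: Silyl triflate–collidine acetal cleavage opens the dioxolane to a pyridinium adduct that water hydrolyses to the aldehyde under non-acidic conditions, so the TBS ethers, the allene, the angelate and the β,γ-position of the alkene are preserved.

Step 12
Reactants: 23 allenyl aldehyde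
Product: 24 bis-TBS eriolangin [(3aR,4S,7aR)-6-[(TBS-oxy)methyl]-3-methylidene-2-oxo-5-[(2S)-5-(TBS-oxy)pentan-2-yl]-2,3,3a,4,7,7a-hexahydro-1-benzofuran-4-yl (2Z)-2-methylbut-2-enoate]
Conditions: Mo(CO)6 (1.2 equiv), DMSO (10 equiv), toluene, 100 °C
Reagents that add atoms: molybdenum hexacarbonyl [Mo].[C-]#[O+].[C-]#[O+].[C-]#[O+].[C-]#[O+].[C-]#[O+].[C-]#[O+] (one CO)
Why: Allenic hetero-Pauson–Khand reaction ([2+2+1] cyclocarbonylation): zerovalent molybdenum couples the aldehyde C=O with the internal allene C=C (closing the cyclohexene), then CO insertion and reductive elimination close the α-methylene-γ-butyrolactone; the metallacycle enforces the cis ring fusion, and the angelate, held pseudoaxial by A(1,2) strain against the sec-alkyl group on the neighbouring alkene carbon, directs the new C–C bond to the opposite face so that it ends up trans to the lactone.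

Step 13
Reactants: 24 bis-TBS eriolangin
Product: 25 eriolangin
Conditions: HF·pyridine, pyridine, THF, 0 °C to rt
Reagents that add atoms: none
Why: Buffered fluoride desilylation removes both primary TBS ethers without touching the α-methylene lactone, the angelate or any stereocentre.

## Compound list

1 | (S)-citronellic acid, (3S)-3,7-dimethyloct-6-enoic acid | C[C@@H](CCC=C(C)C)CC(=O)O | starting material
2 | 1-[(3S)-3,7-dimethyloct-6-enoyl]imidazole | C[C@@H](CCC=C(C)C)CC(=O)n1ccnc1 | intermediate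
3 | (3S)-N-methoxy-N,3,7-trimethyloct-6-enamide | C[C@@H](CCC=C(C)C)CC(=O)N(C)OC | intermediate
4 | (3S)-N-methoxy-N,3-dimethyl-6-oxohexanamide | C[C@@H](CCC=O)CC(=O)N(C)OC | intermediate
5 | (3S)-6-hydroxy-N-methoxy-N,3-dimethylhexanamide | C[C@@H](CCCO)CC(=O)N(C)OC | intermediate
6 | (3S)-6-(TBS-oxy)-N-methoxy-N,3-dimethylhexanamide | C[C@@H](CCCO[Si](C)(C)C(C)(C)C)CC(=O)N(C)OC | intermediate
7 | (tert-butyldimethylsilyloxy)acetaldehyde | O=CCO[Si](C)(C)C(C)(C)C | starting material
8 | lithium (Z)-enolate of 6 | C[C@@H](CCCO[Si](C)(C)C(C)(C)C)/C=C(\O[Li])N(C)OC | intermediate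
9 | 4-(TBS-oxy)-3-hydroxy-N-methoxy-N-methyl-2-[(2S)-5-(TBS-oxy)pentan-2-yl]butanamide (mixture at C-2 and C-3) | C[C@@H](CCCO[Si](C)(C)C(C)(C)C)C(C(O)CO[Si](C)(C)C(C)(C)C)C(=O)N(C)OC | intermediate
10 | 4-(TBS-oxy)-N-methoxy-N-methyl-3-oxo-2-[(2S)-5-(TBS-oxy)pentan-2-yl]butanamide (C-2 epimers) | C[C@@H](CCCO[Si](C)(C)C(C)(C)C)C(C(=O)CO[Si](C)(C)C(C)(C)C)C(=O)N(C)OC | intermediate
11 | (2Z)-4-(TBS-oxy)-N-methoxy-N-methyl-2-[(2S)-5-(TBS-oxy)pentan-2-yl]-3-(tosyloxy)but-2-enamide | C[C@@H](CCCO[Si](C)(C)C(C)(C)C)/C(C(=O)N(C)OC)=C(\CO[Si](C)(C)C(C)(C)C)OS(=O)(=O)c1ccc(C)cc1 | intermediate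
12 | (1,3-dioxolan-2-ylmethyl)zinc bromide (0.5 M in THF) | Br[Zn]CC1OCCO1 | starting material
13 | (2E)-4-(TBS-oxy)-3-(1,3-dioxolan-2-ylmethyl)-N-methoxy-N-methyl-2-[(2S)-5-(TBS-oxy)pentan-2-yl]but-2-enamide | C[C@@H](CCCO[Si](C)(C)C(C)(C)C)/C(C(=O)N(C)OC)=C(\CO[Si](C)(C)C(C)(C)C)CC1OCCO1 | intermediate
14 | O-diisobutylaluminium hemiaminal of 13 | C[C@@H](CCCO[Si](C)(C)C(C)(C)C)/C(C(O[Al](CC(C)C)CC(C)C)N(C)OC)=C(\CO[Si](C)(C)C(C)(C)C)CC1OCCO1 | intermediate
15 | (2E)-4-(TBS-oxy)-3-(1,3-dioxolan-2-ylmethyl)-2-[(2S)-5-(TBS-oxy)pentan-2-yl]but-2-enal | C[C@@H](CCCO[Si](C)(C)C(C)(C)C)/C(C=O)=C(\CO[Si](C)(C)C(C)(C)C)CC1OCCO1 | intermediate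
16 | allenyltributylstannane, tributyl(propa-1,2-dienyl)stannane | CCCC[Sn](CCCC)(CCCC)C=C=C | starting material
17 | (4S,5S)-4,5-diphenyl-2-(prop-2-ynyl)-1,3-ditosyl-1,3,2-diazaborolidine | C#CCB1N(S(=O)(=O)c2ccc(C)cc2)[C@@H](c2ccccc2)[C@H](c2ccccc2)N1S(=O)(=O)c1ccc(C)cc1 | intermediate
18 | (4S,5E)-6-[(TBS-oxy)methyl]-7-(1,3-dioxolan-2-yl)-5-[(2S)-5-(TBS-oxy)pentan-2-yl]hepta-1,2,5-trien-4-ol | C[C@@H](CCCO[Si](C)(C)C(C)(C)C)/C([C@@H](O)C=C=C)=C(\CO[Si](C)(C)C(C)(C)C)CC1OCCO1 | intermediate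
19 | angelic acid, (2Z)-2-methylbut-2-enoic acid | C/C=C(/C)C(=O)O | starting material
20 | angelic 2,4,6-trichlorobenzoic anhydride | C/C=C(/C)C(=O)OC(=O)c1c(Cl)cc(Cl)cc1Cl | intermediate
21 | (4S,5E)-6-[(TBS-oxy)methyl]-7-(1,3-dioxolan-2-yl)-5-[(2S)-5-(TBS-oxy)pentan-2-yl]hepta-1,2,5-trien-4-yl (2Z)-2-methylbut-2-enoate | C[C@@H](CCCO[Si](C)(C)C(C)(C)C)/C([C@@H](OC(=O)/C(C)=C\C)C=C=C)=C(\CO[Si](C)(C)C(C)(C)C)CC1OCCO1 | intermediate
22 | 2,4,6-trimethylpyridinium adduct of opened acetal 21 (N,O-acetal carbon bearing OCH2CH2OTES), triflate salt | C[C@@H](CCCO[Si](C)(C)C(C)(C)C)/C([C@@H](OC(=O)/C(C)=C\C)C=C=C)=C(\CO[Si](C)(C)C(C)(C)C)CC(OCCO[Si](CC)(CC)CC)[n+]1c(C)cc(C)cc1C.[O-]S(=O)(=O)C(F)(F)F | intermediate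
23 | (3E,5S)-3-[(TBS-oxy)methyl]-5-[(2Z)-2-methylbut-2-enoyloxy]-4-[(2S)-5-(TBS-oxy)pentan-2-yl]octa-3,6,7-trienal | C[C@@H](CCCO[Si](C)(C)C(C)(C)C)/C([C@@H](OC(=O)/C(C)=C\C)C=C=C)=C(\CO[Si](C)(C)C(C)(C)C)CC=O | intermediate
24 | bis-TBS eriolangin, (3aR,4S,7aR)-6-[(TBS-oxy)methyl]-3-methylidene-2-oxo-5-[(2S)-5-(TBS-oxy)pentan-2-yl]-2,3,3a,4,7,7a-hexahydro-1-benzofuran-4-yl (2Z)-2-methylbut-2-enoate | C=C1C(=O)O[C@@H]2CC(CO[Si](C)(C)C(C)(C)C)=C([C@@H](C)CCCO[Si](C)(C)C(C)(C)C)[C@@H](OC(=O)/C(C)=C\C)[C@H]12 | intermediate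
25 | eriolangin, (3aR,4S,7aR)-6-(hydroxymethyl)-5-[(2S)-5-hydroxypentan-2-yl]-3-methylidene-2-oxo-2,3,3a,4,7,7a-hexahydro-1-benzofuran-4-yl (2Z)-2-methylbut-2-enoate | C=C1C(=O)O[C@@H]2CC(CO)=C([C@@H](C)CCCO)[C@@H](OC(=O)/C(C)=C\C)[C@H]12 | target

## Step count and risks

Total steps: 13. Longest linear sequence: 13 (from 1; compounds 7, 12, 16 and 19 are bought).

Most likely to fail, step 12 (hetero-Pauson–Khand). The allenylic angelate could ionise on zerovalent molybdenum, the β,γ-unsaturated aldehyde could drift into conjugation at 100 °C, and the facial control by the angelate is a prediction, not a precedent. The fallback takes the ester out of the cyclisation and moves the esterification to the end. It sets out from allenol 18: silylation with TESOTf and 2,6-lutidine gives the TES ether F11, acetal cleavage as in step 11 gives the allenyl aldehyde F12, the same Mo(CO)6/DMSO cyclocarbonylation gives the bicyclic lactone TES ether F13, PPTS in MeOH at 0 °C frees the secondary alcohol F14 in the presence of the two primary TBS ethers, and the angeloylation of step 10 then returns to the route at 24.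

Second, step 9 (asymmetric propargylboration). The aldehyde is a hindered, fully substituted enal, and the sense and level of induction are not secured for this substrate. The fallback sets the carbinol by ketone reduction and builds the allene afterwards. It sets out from enal 15: addition of LiC≡CSiMe3 gives the silylated propargylic alcohol F7 as an epimer mixture, Dess–Martin oxidation gives the ynone F8, transfer hydrogenation with RuCl[(R,R)-TsDPEN](p-cymene) in i-PrOH gives the single carbinol epimer F9, K2CO3 in MeOH gives the terminal alkyne F10, and Crabbé homologation (CuBr, paraformaldehyde, i-Pr2NH, dioxane, reflux) returns to the route at 18.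

Third, step 7 (Negishi coupling). An sp3 zinc reagent with a β-oxygen has to couple at a tetrasubstituted, electron-poor alkenyl tosylate; slow oxidative addition and β-alkoxide loss are the risks. The fallback uses an sp2 partner and an alcohol in place of the acetal, which also removes step 11. It sets out from tosylate 11: Suzuki coupling with potassium vinyltrifluoroborate (Pd(OAc)2, SPhos, K3PO4, THF/H2O) gives the dienamide F1, 9-BBN then NaBO3 hydroborates only the monosubstituted vinyl group to give the primary alcohol F2, TESCl and imidazole give the TES ether F3, i-Bu2AlH gives the enal F4, the propargylboration of step 9 gives the allenol F5, the angeloylation of step 10 gives the angelate F6, and Swern oxidation (oxalyl chloride, DMSO, Et3N), which converts a primary TES ether directly into the aldehyde while primary TBS ethers survive, returns to the route at 23.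

## Further compounds

F1 | step 7 | (2E)-4-(TBS-oxy)-3-ethenyl-N-methoxy-N-methyl-2-[(2S)-5-(TBS-oxy)pentan-2-yl]but-2-enamide | C[C@@H](CCCO[Si](C)(C)C(C)(C)C)/C(C(=O)N(C)OC)=C(\CO[Si](C)(C)C(C)(C)C)C=C
F2 | step 7 | (2E)-4-(TBS-oxy)-3-(2-hydroxyethyl)-N-methoxy-N-methyl-2-[(2S)-5-(TBS-oxy)pentan-2-yl]but-2-enamide | C[C@@H](CCCO[Si](C)(C)C(C)(C)C)/C(C(=O)N(C)OC)=C(\CO[Si](C)(C)C(C)(C)C)CCO
F3 | step 7 | (2E)-4-(TBS-oxy)-N-methoxy-N-methyl-2-[(2S)-5-(TBS-oxy)pentan-2-yl]-3-[2-(TES-oxy)ethyl]but-2-enamide | C[C@@H](CCCO[Si](C)(C)C(C)(C)C)/C(C(=O)N(C)OC)=C(\CO[Si](C)(C)C(C)(C)C)CCO[Si](CC)(CC)CC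
F4 | step 7 | (2E)-4-(TBS-oxy)-2-[(2S)-5-(TBS-oxy)pentan-2-yl]-3-[2-(TES-oxy)ethyl]but-2-enal | C[C@@H](CCCO[Si](C)(C)C(C)(C)C)/C(C=O)=C(\CO[Si](C)(C)C(C)(C)C)CCO[Si](CC)(CC)CC
F5 | step 7 | (4S,5E)-6-[(TBS-oxy)methyl]-5-[(2S)-5-(TBS-oxy)pentan-2-yl]-8-(TES-oxy)octa-1,2,5-trien-4-ol | C[C@@H](CCCO[Si](C)(C)C(C)(C)C)/C([C@@H](O)C=C=C)=C(\CO[Si](C)(C)C(C)(C)C)CCO[Si](CC)(CC)CC
F6 | step 7 | (4S,5E)-6-[(TBS-oxy)methyl]-5-[(2S)-5-(TBS-oxy)pentan-2-yl]-8-(TES-oxy)octa-1,2,5-trien-4-yl (2Z)-2-methylbut-2-enoate | C[C@@H](CCCO[Si](C)(C)C(C)(C)C)/C([C@@H](OC(=O)/C(C)=C\C)C=C=C)=C(\CO[Si](C)(C)C(C)(C)C)CCO[Si](CC)(CC)CC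
F7 | step 9 | trimethylsilylethynyl carbinol from 15 (carbinol epimers; E-alkene and side-chain stereocentre as in 15) | C[C@@H](CCCO[Si](C)(C)C(C)(C)C)/C(C(O)C#C[Si](C)(C)C)=C(\CO[Si](C)(C)C(C)(C)C)CC1OCCO1
F8 | step 9 | trimethylsilylethynyl ketone from F7 | C[C@@H](CCCO[Si](C)(C)C(C)(C)C)/C(C(=O)C#C[Si](C)(C)C)=C(\CO[Si](C)(C)C(C)(C)C)CC1OCCO1
F9 | step 9 | single carbinol epimer of F7 (carbinol arranged in space as in 18) | C[C@@H](CCCO[Si](C)(C)C(C)(C)C)/C([C@@H](O)C#C[Si](C)(C)C)=C(\CO[Si](C)(C)C(C)(C)C)CC1OCCO1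
F10 | step 9 | terminal propargylic alcohol from F9 (carbinol arranged in space as in 18) | C[C@@H](CCCO[Si](C)(C)C(C)(C)C)/C([C@@H](O)C#C)=C(\CO[Si](C)(C)C(C)(C)C)CC1OCCO1
F11 | step 12 | TES ether of allenol 18 | C[C@@H](CCCO[Si](C)(C)C(C)(C)C)/C([C@@H](O[Si](CC)(CC)CC)C=C=C)=C(\CO[Si](C)(C)C(C)(C)C)CC1OCCO1
F12 | step 12 | (3E,5S)-3-[(TBS-oxy)methyl]-4-[(2S)-5-(TBS-oxy)pentan-2-yl]-5-(TES-oxy)octa-3,6,7-trienal | C[C@@H](CCCO[Si](C)(C)C(C)(C)C)/C([C@@H](O[Si](CC)(CC)CC)C=C=C)=C(\CO[Si](C)(C)C(C)(C)C)CC=O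
F13 | step 12 | cis-fused bicyclic α-methylene lactone with a TES ether in place of the angelate of 24 | C=C1C(=O)O[C@@H]2CC(CO[Si](C)(C)C(C)(C)C)=C([C@@H](C)CCCO[Si](C)(C)C(C)(C)C)[C@@H](O[Si](CC)(CC)CC)[C@H]12
F14 | step 12 | cis-fused bicyclic α-methylene lactone with a free secondary alcohol in place of the angelate of 24 | C=C1C(=O)O[C@@H]2CC(CO[Si](C)(C)C(C)(C)C)=C([C@@H](C)CCCO[Si](C)(C)C(C)(C)C)[C@@H](O)[C@H]12
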